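The benzophenone is disconnected at two neighbouring atoms of ring A (C1 bears the side chain; C2, C4 and C6 the oxygens): the C5–C(=O)Ph bond and the C6–OH bond. Both are formed in one operation when benzoic acid adds across a C5–C6 aryne, the C4 oxygen steering oxygen to C6 and the acyl carbon to C5, on a ring that already carries the complete (R)-configured side chain. The precursor is the ortho-silylaryl triflate (Me3Si on C5, OTf on C6) with two MOM ethers and the carbinol as a benzoate, because a silyl ether two carbons from an aryne could be cleaved by fluoride and trap it.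

Key step: step 11

Remark: stock reagents (LiN(i-Pr)2 solution, TBSOTf, PhNTf2, Dess–Martin periodinane, catecholborane, (S)-Me-CBS, i-PrNCO) are taken as purchased; ring A is numbered as above throughout.

Step 1
Reactants: 1 phloroglucinol (benzene-1,3,5-triol)
Product: 2 3,5-bis(methoxymethoxy)phenol
Conditions: MOMCl (2.0 equiv), i-Pr2NEt (2.2 equiv), DMF, 0 °C → rt; chromatography
Reagents that add atoms: chloromethyl methyl ether, COCCl
Why: O-alkylation (MOM protection) of the symmetrical triphenol with two equivalents of MOMCl should give the bis-ether as the main part of a statistical mixture, from which it is separated because the mono-, bis- and tris-ethers differ strongly in polarity.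

Step 2
Reactants: 2 3,5-bis(methoxymethoxy)phenol
Product: 3 3,5-bis(methoxymethoxy)phenyl N-(propan-2-yl)carbamate
Conditions: i-PrNCO (1.3 equiv), Et3N (0.2 equiv), CH2Cl2, rt
Reagents that add atoms: isopropyl isocyanate, CC(C)N=C=O
Why: Base-catalysed addition of the phenol to the isocyanate (carbamoylation) installs a secondary carbamate that is the strongest ortho-director on the ring, masks the C6 oxygen until the side chain is complete, and can later be removed under mild E1cB conditions.

Step 3
Reactants: 3 3,5-bis(methoxymethoxy)phenyl N-(propan-2-yl)carbamate; 4 allyl bromide (3-bromoprop-1-ene)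
Product: 10 2-allyl-3,5-bis(methoxymethoxy)-6-(trimethylsilyl)phenyl N-(propan-2-yl)carbamate, via N-silyl carbamate 5 (not isolated), via first aryllithium 6 (not isolated), via N-silyl aryl silane 7 (not isolated), via second aryllithium 8 (not isolated), via N-silyl allyl arene 9 (not isolated)
Conditions: TBSOTf (1.1 equiv), TMEDA (3 equiv), Et2O, 0 °C → rt; n-BuLi (2.1 equiv), −78 °C; TMSCl (1.1 equiv), −78 → 0 °C; n-BuLi (1.3 equiv), −78 °C; CuBr·SMe2 (10 mol %), allyl bromide (3 equiv), −78 → 0 °C; brief cold aq. NaHSO4 work-up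
Reagents that add atoms: chlorotrimethylsilane, C[Si](C)(C)Cl
Why: Two consecutive directed ortho-metalations in one flask: the carbamate, N-silylated once at the outset, outranks the MOM ethers as director, so the first lithiation should take one of the two equivalent carbons between the carbamate oxygen and a MOM oxygen and is quenched with a near-stoichiometric amount of TMSCl, the second lithiation should take the one remaining carbon next to the carbamate and is allylated under copper catalysis (silicon first, because an allyl group would offer acidic benzylic–allylic protons to the base), and the N–Si bond is hydrolysed only on work-up.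

Step 4
Reactants: 10 2-allyl-3,5-bis(methoxymethoxy)-6-(trimethylsilyl)phenyl N-(propan-2-yl)carbamate
Product: 12 3,5-bis(methoxymethoxy)-2-(2-oxoethyl)-6-(trimethylsilyl)phenyl N-(propan-2-yl)carbamate, via diol 11 (not isolated)
Conditions: OsO4 (2 mol %), NaIO4 (4 equiv), 2,6-lutidine (2 equiv), 1,4-dioxane/H2O 3:1, rt; used crude
Reagents that add atoms: osmium tetroxide, O=[Os](=O)(=O)=O; sodium periodate, [Na+].[O-]I(=O)(=O)=O
Why: Lemieux–Johnson oxidative cleavage (dihydroxylation, then periodate glycol cleavage, buffered by 2,6-lutidine) turns the terminal alkene into the arylacetaldehyde without touching the arene, the aryl silane or the acetals, and no lactol can form because the neighbouring phenol oxygen is still a carbamate.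

Step 5
Reactants: 13 6-methylhept-5-en-2-one
Product: 15 6-methylhepta-1,5-dien-2-yl trifluoromethanesulfonate, via lithium enolate 14 (not isolated)
Conditions: LiN(i-Pr)2 (1.1 equiv), THF, −78 °C; PhNTf2 (1.05 equiv), −78 °C → rt
Reagents that add atoms: N-phenylbis(trifluoromethanesulfonimide), O=S(=O)(N(c1ccccc1)S(=O)(=O)C(F)(F)F)C(F)(F)F
Why: Kinetic deprotonation of the methyl ketone at −78 °C occurs on the methyl group, and O-triflation of that terminal enolate gives the 1,1-disubstituted alkenyl triflate (enol triflate formation).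

Step 6
Reactants: 12 3,5-bis(methoxymethoxy)-2-(2-oxoethyl)-6-(trimethylsilyl)phenyl N-(propan-2-yl)carbamate; 15 6-methylhepta-1,5-dien-2-yl trifluoromethanesulfonate
Product: 17 rac-2-(2-hydroxy-7-methyl-3-methylideneoct-6-en-1-yl)-3,5-bis(methoxymethoxy)-6-(trimethylsilyl)phenyl N-(propan-2-yl)carbamate, via alkenylchromium dichloride 16 (not isolated)
Conditions: CrCl2 (4 equiv), NiCl2 (2 mol %), 15 (2 equiv), degassed DMF, rt
Reagents that add atoms: none
Why: Nozaki–Hiyama–Kishi coupling: nickel-catalysed activation of the alkenyl triflate and transfer to chromium gives a weakly basic alkenylchromium species that adds to the enolisable arylacetaldehyde without deprotonating it or the N–H carbamate; the carbinol is deliberately made racemic and its configuration is set in step 8.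

Step 7
Reactants: 17 rac-2-(2-hydroxy-7-methyl-3-methylideneoct-6-en-1-yl)-3,5-bis(methoxymethoxy)-6-(trimethylsilyl)phenyl N-(propan-2-yl)carbamate
Product: 18 3,5-bis(methoxymethoxy)-2-(7-methyl-3-methylidene-2-oxooct-6-en-1-yl)-6-(trimethylsilyl)phenyl N-(propan-2-yl)carbamate
Conditions: Dess–Martin periodinane (1.5 equiv), NaHCO3, CH2Cl2, 0 °C → rt
Reagents that add atoms: none
Why: Dess–Martin oxidation of the secondary allylic alcohol under buffered neutral conditions should give the α-methylene ketone without migration of the exocyclic double bond.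

Step 8
Reactants: 18 3,5-bis(methoxymethoxy)-2-(7-methyl-3-methylidene-2-oxooct-6-en-1-yl)-6-(trimethylsilyl)phenyl N-(propan-2-yl)carbamate
Product: 19 2-[(2R)-2-hydroxy-7-methyl-3-methylideneoct-6-en-1-yl]-3,5-bis(methoxymethoxy)-6-(trimethylsilyl)phenyl N-(propan-2-yl)carbamate
Conditions: (S)-Me-CBS (0.3 equiv), catecholborane (2 equiv), toluene, −78 °C; MeOH quench, aq. NaHCO3
Reagents that add atoms: none
Why: Corey–Bakshi–Shibata reduction: the enone binds to the catalyst boron anti to its larger α-branched alkenyl group and hydride passes from the coordinated catecholborane to the Si face of the carbonyl, which should set the (R)-carbinol, while catecholborane at −78 °C leaves the isolated alkenes alone.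

Step 9
Reactants: 19 2-[(2R)-2-hydroxy-7-methyl-3-methylideneoct-6-en-1-yl]-3,5-bis(methoxymethoxy)-6-(trimethylsilyl)phenyl N-(propan-2-yl)carbamate
Product: 20 (2R)-7-methyl-3-methylidene-1-[4,6-bis(methoxymethoxy)-2-{[(propan-2-yl)carbamoyl]oxy}-3-(trimethylsilyl)phenyl]oct-6-en-2-yl benzoate
Conditions: BzCl (1.5 equiv), pyridine, DMAP (0.1 equiv), CH2Cl2, 0 °C → rt
Reagents that add atoms: benzoyl chloride, O=C(Cl)c1ccccc1
Why: DMAP-catalysed acylation of the secondary alcohol (the carbamate N–H is far less nucleophilic) gives an ester whose oxygen is too weakly nucleophilic to compete for an aryne, which carries no silyl group that fluoride could remove and has no α-protons.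

Step 10
Reactants: 20 (2R)-7-methyl-3-methylidene-1-[4,6-bis(methoxymethoxy)-2-{[(propan-2-yl)carbamoyl]oxy}-3-(trimethylsilyl)phenyl]oct-6-en-2-yl benzoate
Product: 22 2-[(2R)-2-(benzoyloxy)-7-methyl-3-methylideneoct-6-en-1-yl]-3,5-bis(methoxymethoxy)-6-(trimethylsilyl)phenyl trifluoromethanesulfonate, via phenol 21 (not isolated)
Conditions: Et2NH (1.5 equiv), DBU (2 equiv), MeCN, 40 °C; then PhNTf2 (1.5 equiv), 40 °C
Reagents that add atoms: N-phenylbis(trifluoromethanesulfonimide), O=S(=O)(N(c1ccccc1)S(=O)(=O)C(F)(F)F)C(F)(F)F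
Why: One-pot decarbamoylation–triflation: E1cB loss of isopropyl isocyanate (trapped by Et2NH as a urea) frees the hindered phenoxide, which is triflated in the same flask by PhNTf2, a reagent that leaves the benzoate and all aliphatic positions alone.

Step 11
Reactants: 22 2-[(2R)-2-(benzoyloxy)-7-methyl-3-methylideneoct-6-en-1-yl]-3,5-bis(methoxymethoxy)-6-(trimethylsilyl)phenyl trifluoromethanesulfonate; 23 benzoic acid
Product: 25 (2R)-1-[3-benzoyl-2-hydroxy-4,6-bis(methoxymethoxy)phenyl]-7-methyl-3-methylideneoct-6-en-2-yl benzoate, via aryne 24 (not isolated)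
Conditions: PhCO2H (1.5 equiv), CsF (5 equiv), THF (0.03 M), 125 °C, sealed tube
Reagents that add atoms: none
Why: Fluoride attacks silicon and triflate leaves, giving the C5–C6 aryne 24; benzoate oxygen adds to C6, the C5 aryl anion so formed attacks the adjacent ester carbonyl through a four-membered tetrahedral intermediate, and C–O cleavage gives the ketone and the C6 phenoxide (net insertion of the aryne into the acyl–oxygen bond, an anionic Fries-type 1,3-acyl shift). The closest known reaction type is the fluoride-induced insertion of arynes from ortho-silylaryl triflates into the C–O bond of carboxylic acids, which gives ortho-hydroxyaryl ketones in hot THF. No ring is closed and no stereocentre is formed; the (R)-carbinol is a spectator. The step needs regioselective addition of the carboxylate: the inductively withdrawing C4 oxygen distorts the aryne so that C6 is the more electrophilic end and the negative charge develops on C5 beside that oxygen, while steric differences are small because both aryne carbons have an ortho substituent. It also needs the external carboxylate to outrun internal traps and protonation, which is why the side-chain oxygen is an ester, benzoate is used in excess, and the medium is aprotic.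

Step 12
Reactants: 25 (2R)-1-[3-benzoyl-2-hydroxy-4,6-bis(methoxymethoxy)phenyl]-7-methyl-3-methylideneoct-6-en-2-yl benzoate
Product: 26 {2-hydroxy-3-[(2R)-2-hydroxy-7-methyl-3-methylideneoct-6-en-1-yl]-4,6-bis(methoxymethoxy)phenyl}(phenyl)methanone
Conditions: K2CO3 (2 equiv), MeOH, argon, rt → 40 °C
Reagents that add atoms: none
Why: Base-catalysed transesterification (methanolysis) of the benzoate, helped by the neighbouring phenoxide, frees the secondary alcohol without affecting the MOM ethers, the alkenes or the stereocentre.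

Step 13
Reactants: 26 {2-hydroxy-3-[(2R)-2-hydroxy-7-methyl-3-methylideneoct-6-en-1-yl]-4,6-bis(methoxymethoxy)phenyl}(phenyl)methanone
Product: 27 {2,4,6-trihydroxy-3-[(2R)-2-hydroxy-7-methyl-3-methylideneoct-6-en-1-yl]phenyl}(phenyl)methanone
Conditions: ZnBr2 (2.5 equiv), n-PrSH (5 equiv), CH2Cl2, 0 °C → rt; pH 7 buffer work-up
Reagents that add atoms: none
Why: Lewis-acid-assisted thiolysis of the two MOM acetals is fast and non-protic and the thiol scavenges the methoxymethyl cation, so the allylic alcohol and both alkenes should survive while the free acylphloroglucinol is released.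

Compound list
1 | phloroglucinol (benzene-1,3,5-triol) | Oc1cc(O)cc(O)c1 | starting material
2 | 3,5-bis(methoxymethoxy)phenol | COCOc1cc(O)cc(OCOC)c1 | intermediate
3 | 3,5-bis(methoxymethoxy)phenyl N-(propan-2-yl)carbamate | CC(C)NC(=O)Oc1cc(OCOC)cc(OCOC)c1 | intermediate
4 | allyl bromide (3-bromoprop-1-ene) | C=CCBr | starting material
5 | 3,5-bis(methoxymethoxy)phenyl N-(tert-butyldimethylsilyl)-N-(propan-2-yl)carbamate (not isolated) | CC(C)N(C(=O)Oc1cc(OCOC)cc(OCOC)c1)[Si](C)(C)C(C)(C)C | intermediate
6 | 2-lithio-3,5-bis(methoxymethoxy)phenyl N-(tert-butyldimethylsilyl)-N-(propan-2-yl)carbamate (not isolated) | CC(C)N(C(=O)Oc1cc(OCOC)cc(OCOC)c1[Li])[Si](C)(C)C(C)(C)C | intermediate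
7 | 3,5-bis(methoxymethoxy)-2-(trimethylsilyl)phenyl N-(tert-butyldimethylsilyl)-N-(propan-2-yl)carbamate (not isolated) | CC(C)N(C(=O)Oc1cc(OCOC)cc(OCOC)c1[Si](C)(C)C)[Si](C)(C)C(C)(C)C | intermediate
8 | 2-lithio-3,5-bis(methoxymethoxy)-6-(trimethylsilyl)phenyl N-(tert-butyldimethylsilyl)-N-(propan-2-yl)carbamate (not isolated) | CC(C)N(C(=O)Oc1c([Li])c(OCOC)cc(OCOC)c1[Si](C)(C)C)[Si](C)(C)C(C)(C)C | intermediate
9 | 2-allyl-3,5-bis(methoxymethoxy)-6-(trimethylsilyl)phenyl N-(tert-butyldimethylsilyl)-N-(propan-2-yl)carbamate (not isolated) | C=CCc1c(OCOC)cc(OCOC)c([Si](C)(C)C)c1OC(=O)N(C(C)C)[Si](C)(C)C(C)(C)C | intermediate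
10 | 2-allyl-3,5-bis(methoxymethoxy)-6-(trimethylsilyl)phenyl N-(propan-2-yl)carbamate | C=CCc1c(OCOC)cc(OCOC)c([Si](C)(C)C)c1OC(=O)NC(C)C | intermediate
11 | 2-(2,3-dihydroxypropyl)-3,5-bis(methoxymethoxy)-6-(trimethylsilyl)phenyl N-(propan-2-yl)carbamate (racemic; not isolated) | OCC(O)Cc1c(OCOC)cc(OCOC)c([Si](C)(C)C)c1OC(=O)NC(C)C | intermediate
12 | 3,5-bis(methoxymethoxy)-2-(2-oxoethyl)-6-(trimethylsilyl)phenyl N-(propan-2-yl)carbamate | O=CCc1c(OCOC)cc(OCOC)c([Si](C)(C)C)c1OC(=O)NC(C)C | intermediate
13 | 6-methylhept-5-en-2-one | CC(=O)CCC=C(C)C | starting material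
14 | lithium 6-methylhepta-1,5-dien-2-olate (not isolated) | [Li]OC(=C)CCC=C(C)C | intermediate
15 | 6-methylhepta-1,5-dien-2-yl trifluoromethanesulfonate | C=C(CCC=C(C)C)OS(=O)(=O)C(F)(F)F | intermediate
16 | (6-methylhepta-1,5-dien-2-yl)chromium dichloride (not isolated) | C=C(CCC=C(C)C)[Cr](Cl)Cl | intermediate
17 | rac-2-(2-hydroxy-7-methyl-3-methylideneoct-6-en-1-yl)-3,5-bis(methoxymethoxy)-6-(trimethylsilyl)phenyl N-(propan-2-yl)carbamate | C=C(CCC=C(C)C)C(O)Cc1c(OCOC)cc(OCOC)c([Si](C)(C)C)c1OC(=O)NC(C)C | intermediate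
18 | 3,5-bis(methoxymethoxy)-2-(7-methyl-3-methylidene-2-oxooct-6-en-1-yl)-6-(trimethylsilyl)phenyl N-(propan-2-yl)carbamate | C=C(CCC=C(C)C)C(=O)Cc1c(OCOC)cc(OCOC)c([Si](C)(C)C)c1OC(=O)NC(C)C | intermediate
19 | 2-[(2R)-2-hydroxy-7-methyl-3-methylideneoct-6-en-1-yl]-3,5-bis(methoxymethoxy)-6-(trimethylsilyl)phenyl N-(propan-2-yl)carbamate | C=C(CCC=C(C)C)[C@H](O)Cc1c(OCOC)cc(OCOC)c([Si](C)(C)C)c1OC(=O)NC(C)C | intermediate
20 | (2R)-7-methyl-3-methylidene-1-[4,6-bis(methoxymethoxy)-2-{[(propan-2-yl)carbamoyl]oxy}-3-(trimethylsilyl)phenyl]oct-6-en-2-yl benzoate | C=C(CCC=C(C)C)[C@H](OC(=O)c1ccccc1)Cc1c(OCOC)cc(OCOC)c([Si](C)(C)C)c1OC(=O)NC(C)C | intermediate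
21 | (2R)-1-[2-hydroxy-4,6-bis(methoxymethoxy)-3-(trimethylsilyl)phenyl]-7-methyl-3-methylideneoct-6-en-2-yl benzoate (not isolated) | C=C(CCC=C(C)C)[C@H](OC(=O)c1ccccc1)Cc1c(OCOC)cc(OCOC)c([Si](C)(C)C)c1O | intermediate
22 | 2-[(2R)-2-(benzoyloxy)-7-methyl-3-methylideneoct-6-en-1-yl]-3,5-bis(methoxymethoxy)-6-(trimethylsilyl)phenyl trifluoromethanesulfonate | C=C(CCC=C(C)C)[C@H](OC(=O)c1ccccc1)Cc1c(OCOC)cc(OCOC)c([Si](C)(C)C)c1OS(=O)(=O)C(F)(F)F | intermediate
23 | benzoic acid | O=C(O)c1ccccc1 | starting material
24 | 3-[(2R)-2-(benzoyloxy)-7-methyl-3-methylideneoct-6-en-1-yl]-4,6-bis(methoxymethoxy)benzyne, triple bond between ring carbons C5 and C6 (not isolated) | C=C(CCC=C(C)C)[C@H](OC(=O)c1ccccc1)CC1=C(OCOC)C=C(OCOC)C#C1 | intermediate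
25 | (2R)-1-[3-benzoyl-2-hydroxy-4,6-bis(methoxymethoxy)phenyl]-7-methyl-3-methylideneoct-6-en-2-yl benzoate | C=C(CCC=C(C)C)[C@H](OC(=O)c1ccccc1)Cc1c(OCOC)cc(OCOC)c(C(=O)c2ccccc2)c1O | intermediate
26 | {2-hydroxy-3-[(2R)-2-hydroxy-7-methyl-3-methylideneoct-6-en-1-yl]-4,6-bis(methoxymethoxy)phenyl}(phenyl)methanone | C=C(CCC=C(C)C)[C@H](O)Cc1c(OCOC)cc(OCOC)c(C(=O)c2ccccc2)c1O | intermediate
27 | {2,4,6-trihydroxy-3-[(2R)-2-hydroxy-7-methyl-3-methylideneoct-6-en-1-yl]phenyl}(phenyl)methanone | C=C(CCC=C(C)C)[C@H](O)Cc1c(O)cc(O)c(C(=O)c2ccccc2)c1O | target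

Total step count: 13. Longest linear sequence: 12 steps (steps 1–4 and 6–13, from 1 to 27); step 5 is a one-step side branch.

Steps most likely to fail

Step 11. The aryne may be consumed inside the molecule before benzoate arrives, either by the 1,1-disubstituted alkene of the side chain (ene reaction or [2+2] addition) or by the ester oxygen of the side-chain benzoate. Benzoate may also add at C5 instead of C6, or the C5 aryl anion may be protonated before the acyl shift, so that only O-arylation results. The fallback installs the benzoyl group first by classical chemistry and sets out from 1 and 23. Friedel–Crafts acylation of 1 with 23 (BF3·OEt2, 90 °C) would give (2,4,6-trihydroxyphenyl)(phenyl)methanone F1. MOMCl/i-Pr2NEt, which leaves the chelated hydroxyl free, would give [2-hydroxy-4,6-bis(methoxymethoxy)phenyl](phenyl)methanone F2. O-Allylation with 4 (K2CO3, DMF) would give [2-(allyloxy)-4,6-bis(methoxymethoxy)phenyl](phenyl)methanone F3. Aromatic Claisen rearrangement (N,N-diethylaniline, 190 °C) would move the allyl group to the only free ortho carbon and give [3-allyl-2-hydroxy-4,6-bis(methoxymethoxy)phenyl](phenyl)methanone F4. Silylation (TBSOTf, 2,6-lutidine) would give {3-allyl-2-[(tert-butyldimethylsilyl)oxy]-4,6-bis(methoxymethoxy)phenyl}(phenyl)methanone F5, and Lemieux–Johnson cleavage the arylacetaldehyde {3-benzoyl-2-[(tert-butyldimethylsilyl)oxy]-4,6-bis(methoxymethoxy)phenyl}acetaldehyde F6. Nozaki–Hiyama–Kishi coupling with 15 would give the racemic allylic alcohol F7, Dess–Martin oxidation the enone F8, and Corey–Bakshi–Shibata reduction as in step 8 the (R)-alcohol F9; the doubly ortho-substituted diaryl ketone should be much less reactive than the enone. TBAF would then remove the aryl silyl ether, and the fallback comes back to the route at 26, from which step 13 leads to 27.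

Step 3. The one-flask sequence may stall after the first silylation, or leftover chlorosilane may intercept the second aryllithium. The second lithiation may also occur at the carbon between the two MOM ethers instead of the carbon next to the carbamate, or the carbamoyl group may migrate to carbon (anionic Fries shift) before the allyl group is delivered. The fallback separates the two substitutions and replaces the second metalation by an oxygen-to-carbon allyl transfer; it sets out from 3. The silylation alone (TBSOTf, TMEDA; n-BuLi; excess TMSCl; cold aq. NaHSO4 work-up, passing through 5, 6 and 7) would give 3,5-bis(methoxymethoxy)-2-(trimethylsilyl)phenyl N-(propan-2-yl)carbamate F10, which is purified. Et2NH/DBU (MeCN, 40 °C) would remove the carbamate and give 3,5-bis(methoxymethoxy)-2-(trimethylsilyl)phenol F11. Allyl bromide 4 and K2CO3 in acetone would give 1-(allyloxy)-3,5-bis(methoxymethoxy)-2-(trimethylsilyl)benzene F12. Aromatic Claisen rearrangement in N,N-diethylaniline at 180 °C would deliver the allyl group to the single unsubstituted ortho carbon and give 2-allyl-3,5-bis(methoxymethoxy)-6-(trimethylsilyl)phenol F13. i-PrNCO/Et3N would re-form the carbamate, and the fallback comes back to the route at 10.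

Step 13. During acetal cleavage the free carbinol may capture the methoxymethyl cation (cyclic formal with a neighbouring phenol), or the Lewis acid may ionise the allylic alcohol so that a phenol closes onto the side chain. The fallback reverses the last two operations so that the carbinol oxygen stays acylated while the acetals are cleaved, and sets out from 25. ZnBr2/n-PrSH (CH2Cl2, 0 °C) would give (2R)-1-(3-benzoyl-2,4,6-trihydroxyphenyl)-7-methyl-3-methylideneoct-6-en-2-yl benzoate F14. K2CO3/MeOH under argon would then cleave the benzoate, and the fallback arrives at 27.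

Further compounds
F1 | step 11 | (2,4,6-trihydroxyphenyl)(phenyl)methanone | O=C(c1ccccc1)c1c(O)cc(O)cc1O
F2 | step 11 | [2-hydroxy-4,6-bis(methoxymethoxy)phenyl](phenyl)methanone | O=C(c1ccccc1)c1c(O)cc(OCOC)cc1OCOC
F3 | step 11 | [2-(allyloxy)-4,6-bis(methoxymethoxy)phenyl](phenyl)methanone | C=CCOc1cc(OCOC)cc(OCOC)c1C(=O)c1ccccc1
F4 | step 11 | [3-allyl-2-hydroxy-4,6-bis(methoxymethoxy)phenyl](phenyl)methanone | C=CCc1c(OCOC)cc(OCOC)c(C(=O)c2ccccc2)c1O
F5 | step 11 | {3-allyl-2-[(tert-butyldimethylsilyl)oxy]-4,6-bis(methoxymethoxy)phenyl}(phenyl)methanone | C=CCc1c(OCOC)cc(OCOC)c(C(=O)c2ccccc2)c1O[Si](C)(C)C(C)(C)C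
F6 | step 11 | {3-benzoyl-2-[(tert-butyldimethylsilyl)oxy]-4,6-bis(methoxymethoxy)phenyl}acetaldehyde | O=CCc1c(OCOC)cc(OCOC)c(C(=O)c2ccccc2)c1O[Si](C)(C)C(C)(C)C
F7 | step 11 | rac-{2-[(tert-butyldimethylsilyl)oxy]-3-(2-hydroxy-7-methyl-3-methylideneoct-6-en-1-yl)-4,6-bis(methoxymethoxy)phenyl}(phenyl)methanone | C=C(CCC=C(C)C)C(O)Cc1c(OCOC)cc(OCOC)c(C(=O)c2ccccc2)c1O[Si](C)(C)C(C)(C)C
F8 | step 11 | 1-{3-benzoyl-2-[(tert-butyldimethylsilyl)oxy]-4,6-bis(methoxymethoxy)phenyl}-7-methyl-3-methylideneoct-6-en-2-one | C=C(CCC=C(C)C)C(=O)Cc1c(OCOC)cc(OCOC)c(C(=O)c2ccccc2)c1O[Si](C)(C)C(C)(C)C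
F9 | step 11 | {2-[(tert-butyldimethylsilyl)oxy]-3-[(2R)-2-hydroxy-7-methyl-3-methylideneoct-6-en-1-yl]-4,6-bis(methoxymethoxy)phenyl}(phenyl)methanone | C=C(CCC=C(C)C)[C@H](O)Cc1c(OCOC)cc(OCOC)c(C(=O)c2ccccc2)c1O[Si](C)(C)C(C)(C)C
F10 | step 3 | 3,5-bis(methoxymethoxy)-2-(trimethylsilyl)phenyl N-(propan-2-yl)carbamate | CC(C)NC(=O)Oc1cc(OCOC)cc(OCOC)c1[Si](C)(C)C
F11 | step 3 | 3,5-bis(methoxymethoxy)-2-(trimethylsilyl)phenol | COCOc1cc(O)c([Si](C)(C)C)c(OCOC)c1
F12 | step 3 | 1-(allyloxy)-3,5-bis(methoxymethoxy)-2-(trimethylsilyl)benzene | C=CCOc1cc(OCOC)cc(OCOC)c1[Si](C)(C)C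
F13 | step 3 | 2-allyl-3,5-bis(methoxymethoxy)-6-(trimethylsilyl)phenol | C=CCc1c(OCOC)cc(OCOC)c([Si](C)(C)C)c1O
F14 | step 13 | (2R)-1-(3-benzoyl-2,4,6-trihydroxyphenyl)-7-methyl-3-methylideneoct-6-en-2-yl benzoate | C=C(CCC=C(C)C)[C@H](OC(=O)c1ccccc1)Cc1c(O)cc(O)c(C(=O)c2ccccc2)c1O
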